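**Plan**

Locants follow carotenoid usage: ring C1 (CMe2) to C6, chain C7≡C8–C9(Me)=C10–C11=C12–C13(Me)=C14–C15=C15'–C14'=C13'(Me)–C12'–C11'–C10'(OH).
Retrosynthesis: cut C8–C9 to a ring terminal alkyne and a tetraenyne that carries C9≡C10 as a triple bond; cut C14'–C15' (Negishi) to a trienyl iodide and pent-4-yn-1-ol; cut C15=C15' (Takai) and C11=C12 (Horner–Wadsworth–Emmons) back to but-2-ynal and a C5 phosphonate; cut C6–C7 (Sonogashira) back to the enol triflate of a hydroxy-trimethylcyclohexanone.
Forward: the six-membered ring is bought intact and only its C5=C6 alkene is made (enol triflation); the chain is joined in the order C11=C12, C15=C15', C14'–C15' and last C8–C9, by syn addition of the alkyne C8–H bond across C9≡C10 with both hydroxyls free.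
Enabling feature: C9 of the tetraenyne carries only a methyl group while C10 carries the C11–C14' tetraene, which should steer an alkynyl–metal to C9; the ring alkyne is flanked by the C1 gem-dimethyl and C5 methyl groups of the cyclohexene, which should block its self-dimerization.
Stereochemistry: C3 (R) comes from (4R,6R)-actinol; 9E from the syn addition, 11E from the olefination, 13E from the phosphonate, 15E from the iodo-olefination, 13'E from syn-carboalumination.

Key step: step 11

Remark: (4R,6R)-actinol 1 is taken as a purchasable chiral-pool ketone; its methyl-bearing stereocentre is destroyed in step 2, so only the carbinol configuration matters.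

**Step 1**
Reactants: 1 (4R,6R)-4-hydroxy-2,2,6-trimethylcyclohexan-1-one (actinol)
Product: 2 (4R,6R)-4-[(tert-butyldimethylsilyl)oxy]-2,2,6-trimethylcyclohexan-1-one
Conditions: TBSCl, imidazole, DMF, rt
Reagents that add atoms: tert-butyldimethylsilyl chloride, CC(C)(C)[Si](C)(C)Cl
Why: Imidazole-promoted silyl ether formation masks the only hydroxyl before the strong base of step 2 and does not touch the carbinol stereocentre.

**Step 2**
Reactants: 2 (4R,6R)-4-[(tert-butyldimethylsilyl)oxy]-2,2,6-trimethylcyclohexan-1-one
Product: 4 (4R)-4-[(tert-butyldimethylsilyl)oxy]-2,6,6-trimethylcyclohex-1-en-1-yl trifluoromethanesulfonate, via lithium enolate 3 (not isolated)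
Conditions: LiN(iPr)2, THF, −78 °C; then PhNTf2, −78 °C → rt
Reagents that add atoms: N-phenylbis(trifluoromethanesulfonimide), O=S(=O)(N(c1ccccc1)S(=O)(=O)C(F)(F)F)C(F)(F)F
Why: Enol triflate formation: the ketone has a single α-hydrogen (on the methyl-bearing carbon, the other α-carbon being quaternary), so deprotonation and O-sulfonylation should give one regioisomer and create the tetrasubstituted C5=C6 ring alkene, while the methyl-bearing stereocentre is erased on purpose and the silyloxy-bearing one is unaffected.

**Step 3**
Reactants: 4 (4R)-4-[(tert-butyldimethylsilyl)oxy]-2,6,6-trimethylcyclohex-1-en-1-yl trifluoromethanesulfonate; 5 ethynyltrimethylsilane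
Product: 6 tert-butyldimethyl({(1R)-3,5,5-trimethyl-4-[(trimethylsilyl)ethynyl]cyclohex-3-en-1-yl}oxy)silane
Conditions: Pd(PPh3)4 (5 mol %), CuI (10 mol %), Et3N, DMF, 50 °C
Reagents that add atoms: none
Why: Sonogashira coupling of the enol triflate (oxidative addition of zerovalent palladium into C–OTf, transfer of the copper acetylide, reductive elimination) should form the C6–C7 bond, and the silyl cap on the alkyne prevents a second coupling.

**Step 4**
Reactants: 6 tert-butyldimethyl({(1R)-3,5,5-trimethyl-4-[(trimethylsilyl)ethynyl]cyclohex-3-en-1-yl}oxy)silane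
Product: 7 (1R)-4-ethynyl-3,5,5-trimethylcyclohex-3-en-1-ol
Conditions: Bu4NF (2.5 equiv), THF, 0 °C → rt
Reagents that add atoms: none
Why: Fluoride-induced desilylation should cleave both the C(sp)–Si and the O–Si bond in one operation, freeing the terminal alkyne and the C3 hydroxyl without risk to the enyne.

**Step 5**
Reactants: 8 but-2-yn-1-ol
Product: 9 but-2-ynal
Conditions: MnO2 (activated, excess), CH2Cl2, rt
Reagents that add atoms: none
Why: MnO2 oxidation of a propargylic alcohol stops at the ynal, which is volatile and is therefore carried on as a CH2Cl2 solution.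

**Step 6**
Reactants: 10 ethyl (2E)-4-(diethoxyphosphoryl)-3-methylbut-2-enoate; 9 but-2-ynal
Product: 12 ethyl (2E,4E)-3-methylocta-2,4-dien-6-ynoate, via lithiated phosphonate 11 (not isolated)
Conditions: LiN(SiMe3)2, THF, −78 °C; then 9, −78 → 0 °C
Reagents that add atoms: none
Why: Horner–Wadsworth–Emmons olefination through the phosphorus-bearing carbon of the vinylogous phosphonate anion should give the 11E alkene by elimination from the favoured adduct and the 13E geometry from the more stable transoid anion, a minor 13Z isomer being removable by chromatography.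

**Step 7**
Reactants: 12 ethyl (2E,4E)-3-methylocta-2,4-dien-6-ynoate
Product: 13 (2E,4E)-3-methylocta-2,4-dien-6-yn-1-ol
Conditions: iBu2AlH (2.2 equiv), CH2Cl2, −78 °C; aq. KNaC4H4O6
Reagents that add atoms: none
Why: Hydride reduction of the conjugated ester by two 1,2-additions should give the allylic alcohol at low temperature without attack on the enyne or the diene.

**Step 8**
Reactants: 13 (2E,4E)-3-methylocta-2,4-dien-6-yn-1-ol
Product: 14 (2E,4E)-3-methylocta-2,4-dien-6-ynal
Conditions: MnO2, CH2Cl2, rt, dark
Reagents that add atoms: none
Why: MnO2 oxidation of the dienylic alcohol should give the aldehyde under neutral conditions that preserve both alkene geometries.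

**Step 9**
Reactants: 14 (2E,4E)-3-methylocta-2,4-dien-6-ynal
Product: 15 (1E,3E,5E)-1-iodo-4-methylnona-1,3,5-trien-7-yne
Conditions: CrCl2 (6 equiv), CHI3 (2 equiv), THF–1,4-dioxane, 0 °C → rt, dark
Reagents that add atoms: iodoform, IC(I)I
Why: Takai olefination: the geminal dichromium reagent formed from CHI3 and divalent chromium adds to the aldehyde and eliminates with the large groups anti, which should give the 15E iodoalkene and leave the conjugated alkyne untouched.

**Step 10**
Reactants: 16 pent-4-yn-1-ol; 15 (1E,3E,5E)-1-iodo-4-methylnona-1,3,5-trien-7-yne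
Product: 19 (4E,6E,8E,10E)-4,9-dimethyltetradeca-4,6,8,10-tetraen-12-yn-1-ol, via alkenylalane 17 (not isolated), via alkenylzinc chloride 18 (not isolated)
Conditions: AlMe3 (3 equiv), Cp2ZrCl2 (0.25 equiv), CH2Cl2, 0 °C → rt; volatiles removed; then ZnCl2, 15, Pd(PPh3)4 (5 mol %), THF, rt, dark
Reagents that add atoms: trimethylaluminium, C[Al](C)C
Why: Zirconium-catalysed syn-carboalumination puts the methyl group on the internal and aluminium on the terminal alkyne carbon (13'E fixed by the syn addition), and transmetalation via zinc to palladium followed by Negishi coupling with the iodide should join C14' to C15' with retention at both sp2 carbons.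

**Step 11**
Reactants: 7 (1R)-4-ethynyl-3,5,5-trimethylcyclohex-3-en-1-ol; 19 (4E,6E,8E,10E)-4,9-dimethyltetradeca-4,6,8,10-tetraen-12-yn-1-ol
Product: 20 (1R)-4-[(3E,5E,7E,9E,11E)-15-hydroxy-3,7,12-trimethylpentadeca-3,5,7,9,11-pentaen-1-yn-1-yl]-3,5,5-trimethylcyclohex-3-en-1-ol
Conditions: [Rh(OH)(cod)]2 (2.5 mol %), rac-BINAP (6 mol %), 1,4-dioxane, 60 °C, 7 (1.3 equiv) added over 6 h, dark
Reagents that add atoms: none
Why: Proposed new method: the BINAP-ligated rhodium hydroxide (monovalent rhodium) should deprotonate the terminal alkyne of 7 to an alkynylrhodium species, which adds syn across the C9≡C10 triple bond of 19 with C8 going to the methyl-bearing C9 and rhodium to C10, and the alkenylrhodium is then protonated with retention by a second molecule of 7 or by a hydroxyl group, so that C8 and the new C10–H are cis and the 9E enyne results. The closest known reaction type is the rhodium- or palladium-catalysed hydroalkynylation (cross-dimerization) of internal aryl–alkyl alkynes and of alkynoates with bulky terminal alkynes, which also runs by syn alkynylmetalation and protonolysis; it has not been shown with a polyenyl-substituted alkyne as acceptor or with a cyclohexenylacetylene as donor. No ring is closed and no stereocentre is formed; the one new stereo-element, the C9=C10 geometry, is fixed by the suprafacial insertion. The step needs regioselectivity for C9 over C10, which the substrate should supply because C9 carries only a methyl group while C10 bears the tetraene that stabilizes the adjacent carbon–rhodium bond, as the aryl group does in 1-arylpropynes. It needs cross- over homo-coupling, which the C1 gem-dimethyl and C5 methyl groups beside the donor alkyne should supply by hindering insertion of 7 into its own alkynylrhodium (helped by slow addition), and it needs the alkyne to react in preference to the di- and trisubstituted alkenes of the tetraene, which are not expected to insert. The two free hydroxyls are spectators that can shuttle protons, so the union needs no protecting group and uses every atom of both partners.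

**Compound list**

1 | (4R,6R)-4-hydroxy-2,2,6-trimethylcyclohexan-1-one (actinol) | O=C1C(C)(C)C[C@H](O)C[C@H]1C | starting material
2 | (4R,6R)-4-[(tert-butyldimethylsilyl)oxy]-2,2,6-trimethylcyclohexan-1-one | O=C1C(C)(C)C[C@H](O[Si](C)(C)C(C)(C)C)C[C@H]1C | intermediate
3 | lithium (4R)-4-[(tert-butyldimethylsilyl)oxy]-2,6,6-trimethylcyclohex-1-en-1-olate (not isolated) | [Li+].CC1=C([O-])C(C)(C)C[C@H](O[Si](C)(C)C(C)(C)C)C1 | intermediate
4 | (4R)-4-[(tert-butyldimethylsilyl)oxy]-2,6,6-trimethylcyclohex-1-en-1-yl trifluoromethanesulfonate | CC1=C(OS(=O)(=O)C(F)(F)F)C(C)(C)C[C@H](O[Si](C)(C)C(C)(C)C)C1 | intermediate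
5 | ethynyltrimethylsilane | C#C[Si](C)(C)C | starting material
6 | tert-butyldimethyl({(1R)-3,5,5-trimethyl-4-[(trimethylsilyl)ethynyl]cyclohex-3-en-1-yl}oxy)silane | CC1=C(C#C[Si](C)(C)C)C(C)(C)C[C@H](O[Si](C)(C)C(C)(C)C)C1 | intermediate
7 | (1R)-4-ethynyl-3,5,5-trimethylcyclohex-3-en-1-ol | CC1=C(C#C)C(C)(C)C[C@H](O)C1 | intermediate
8 | but-2-yn-1-ol | CC#CCO | starting material
9 | but-2-ynal | CC#CC=O | intermediate
10 | ethyl (2E)-4-(diethoxyphosphoryl)-3-methylbut-2-enoate | CCOC(=O)/C=C(\C)CP(=O)(OCC)OCC | starting material
11 | lithium salt of the γ-deprotonated phosphonate 10 (not isolated) | CCOC(=O)/C=C(\C)[CH-]P(=O)(OCC)OCC.[Li+] | intermediate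
12 | ethyl (2E,4E)-3-methylocta-2,4-dien-6-ynoate | CC#C/C=C/C(C)=C/C(=O)OCC | intermediate
13 | (2E,4E)-3-methylocta-2,4-dien-6-yn-1-ol | CC#C/C=C/C(C)=C/CO | intermediate
14 | (2E,4E)-3-methylocta-2,4-dien-6-ynal | CC#C/C=C/C(C)=C/C=O | intermediate
15 | (1E,3E,5E)-1-iodo-4-methylnona-1,3,5-trien-7-yne | CC#C/C=C/C(C)=C/C=C/I | intermediate
16 | pent-4-yn-1-ol | C#CCCCO | starting material
17 | {(1E)-5-[(dimethylalumanyl)oxy]-2-methylpent-1-en-1-yl}dimethylalumane (not isolated) | C[Al](C)/C=C(\C)CCCO[Al](C)C | intermediate
18 | {(1E)-5-[(dimethylalumanyl)oxy]-2-methylpent-1-en-1-yl}zinc chloride (not isolated) | Cl[Zn]/C=C(\C)CCCO[Al](C)C | intermediate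
19 | (4E,6E,8E,10E)-4,9-dimethyltetradeca-4,6,8,10-tetraen-12-yn-1-ol | CC#C/C=C/C(C)=C/C=C/C=C(\C)CCCO | intermediate
20 | (1R)-4-[(3E,5E,7E,9E,11E)-15-hydroxy-3,7,12-trimethylpentadeca-3,5,7,9,11-pentaen-1-yn-1-yl]-3,5,5-trimethylcyclohex-3-en-1-ol | CC1=C(C#C/C(C)=C/C=C/C(C)=C/C=C/C=C(\C)CCCO)C(C)(C)C[C@H](O)C1 | target

**Totals and risks**

Total step count: 11. Longest linear sequence: 7 steps (steps 5 to 11, from but-2-yn-1-ol).

Steps most likely to fail:

1. Step 11 (Proposed new method). Insertion of the C9≡C10 alkyne into the alkynylrhodium may be slow or regiochemically unselective, head-to-head dimerization of the donor alkyne may compete, and the tetraene may bind and deactivate the rhodium. The fallback uses known chemistry, sets out from 19 and 7 and comes back at 20. Copper-catalysed protoboration of 19 (B2pin2, CuCl, P(p-tol)3, NaOtBu, MeOH, THF, rt) adds boron syn to the methyl-bearing carbon distal to the polyene, and methanol protonates the carbon–copper bond; this should give the C9 pinacol boronate F1. Bromination of the alkyne terminus of 7 (NBS, AgNO3 cat., acetone, rt) should give the bromoalkyne F2. Suzuki–Miyaura coupling of F1 with F2 (Pd(PPh3)4, aq. K3PO4, THF, rt) then joins C8 to C9 with retention and should give 20.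

2. Step 10. A methyl group may transfer to palladium in place of the alkenyl group, the alkenylalane may be protonated before coupling, and the light- and Lewis-acid-sensitive trienyl iodide may decompose in the aluminium-rich mixture. The fallback sets out from 16 and comes back at 19, with 15 as the unchanged partner. The carboalumination of 16 is run as before but quenched with I2 (THF, −30 °C), which should give (4E)-5-iodo-4-methylpent-4-en-1-ol F3. Miyaura borylation (B2pin2, PdCl2(PPh3)2, PPh3, KOPh, toluene, 50 °C) should convert it with retention into the alkenyl pinacol boronate F4. This isolable, aluminium-free nucleophile is coupled with 15 under Suzuki–Miyaura conditions (Pd(PPh3)4, aq. K3PO4, THF, rt) to give 19.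

3. Step 9. The elimination from the chromium adducts may be incompletely E-selective, and excess divalent chromium may cause reductive pinacol-type coupling of the enal. The fallback sets out from 14 and comes back at 15. Colvin homologation of the aldehyde (Me3SiCHN2, LiN(iPr)2, THF, −78 °C → rt) should give the terminal dienediyne F5. Hydrozirconation of its terminal alkyne with Cp2Zr(H)Cl (THF, rt), which is much faster than addition to the internal methyl alkyne, followed by iodinolysis (I2, 0 °C), should give 15 with the 15E geometry fixed by the syn addition.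

**Further compounds**

F1 | step 11 | (4E,6E,8E,10E,12Z)-4,9-dimethyl-13-(4,4,5,5-tetramethyl-1,3,2-dioxaborolan-2-yl)tetradeca-4,6,8,10,12-pentaen-1-ol | B1(OC(C)(C)C(C)(C)O1)/C(C)=C/C=C/C(C)=C/C=C/C=C(\C)CCCO
F2 | step 11 | (1R)-4-(bromoethynyl)-3,5,5-trimethylcyclohex-3-en-1-ol | CC1=C(C#CBr)C(C)(C)C[C@H](O)C1
F3 | step 10 | (4E)-5-iodo-4-methylpent-4-en-1-ol | OCCC/C(C)=C/I
F4 | step 10 | (4E)-4-methyl-5-(4,4,5,5-tetramethyl-1,3,2-dioxaborolan-2-yl)pent-4-en-1-ol | OCCC/C(C)=C/B1OC(C)(C)C(C)(C)O1
F5 | step 9 | (3E,5E)-4-methylnona-3,5-dien-1,7-diyne | CC#C/C=C/C(C)=C/C#C
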